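Time is what I hand over: the bath stays put, and the clock is what you read. The closed runs blue, grey and ochre hold the same substrate and partner and differ in protic impurity, yet blue and grey both read 26 % at 50 min, so leave the impurity alone.

common to all: substrate 0.057 M

|  | partner | protic impurity | remark | time |
|---|---|---|---|---|
| blue | 0.0342 M | 2.85 mM | run made earlier |  |
| grey | 0.0342 M | 1.4 mM | run made earlier |  |
| ochre | 0.0342 M | 2.1 mM | run made earlier |  |
| midnight | 0.0342 M | 2.85 mM | a single well-mixed tank run continuously and read at steady state, 50 min in it on average |  |
| spring | 0.0342 M (fed, over 40.0 min) | 2.85 mM | a stirred flask in which partner is dosed at a steady rate over 40.0 min without added volume, worked up at 50 min | 50 min |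
| summer | 0.0342 M | 2.85 mM | plug flow through a tube for 50 min, no back-mixing | 50 min |
| dawn | 0.0342 M | 2.85 mM | a closed flask charged with all of it at once and left for 50 min | 50 min |

| run | time / min | target / % |
|---|---|---|
| blue | 4.00 | 4 |
| blue | 6.00 | 8 |
| blue | 10.0 | 8 |
| blue | 15.0 | 12 |
| blue | 20.0 | 14 |
| blue | 30.0 | 19 |
| blue | 50.0 | 26 |
| grey | 3.00 | 4 |
| grey | 10.0 | 7 |
| grey | 15.0 | 13 |
| grey | 25.0 | 17 |
| grey | 40.0 | 21 |
| grey | 50.0 | 26 |
| grey | 60.0 | 26 |
| ochre | 8.00 | 6 |
| ochre | 15.0 | 12 |
| ochre | 25.0 | 17 |
| ochre | 30.0 | 19 |
| ochre | 40.0 | 22 |
| ochre | 50.0 | 26 |
| ochre | 60.0 | 28 |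

(scatter of a reading: 1.5 percentage points)

- the stated concentrations are those of everything mixed, before any reaction; amounts are the same in each set-up
- the feed brings no volume worth counting
- the earlier runs were made in a closed, stirred flask
- a reading or a percentage of target counts all its forms, free or not

* the set-up with the highest amount of target at the outlet or at the end, in percent of the substrate put in ("none" if the first two lie within 2 percentage points) (midnight / spring / summer / dawn / none)
* amount of target at the outlet or at the end, in percent of the substrate put in, midnight
* amount of target at the outlet or at the end, in percent of the substrate put in, spring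
* amount of target at the outlet or at the end, in percent of the substrate put in, summer
* amount of target at the outlet or at the end, in percent of the substrate put in, dawn

My measure is the early half-life, the time in which substrate halves if it keeps leaving for target at blue's opening pace. It is a reading and carries the scatter:

early half-life = ln(2) × 15.0 min / −ln(1 − 12 %) = 81.3 min

mark at 50 min = 1 − 2^(−50 min / early half-life) = 34.7 %

Blue ends lower than this mark, so its pace sags. When you come, dawn and summer, with blue's charge and history, should stand near 26 %. Don't touch the feed in spring: its partner history differs from blue's, and blue, grey and ochre all hold 0.0342 M of partner, so they give no comparison of partner levels, and I hold spring against the mark.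

The forecast gives 20 % for midnight, 18 % for spring, 26 % for summer and 26 % for dawn, and it says “Flask and tube tie, so best is none.”

Midnight gives 21.5 %, spring 32.6 %, summer 25.1 % and dawn 25.1 %, so the best is spring, 15 percentage points above the forecast for spring and 2 points under my mark.

    substrate + partner ⇌ intermediate (K = 200 M⁻¹, k = 1.80 M⁻¹ min⁻¹)
    intermediate → side product A (k = 0.0160 min⁻¹)
    substrate → target (k = 0.0110 min⁻¹)
    intermediate → side product B (k = 0.0160 min⁻¹)
    substrate + target ⇌ idle adduct, settled at all times (K = 12.0 M⁻¹)
    partner + protic impurity → quenched reagent (k = 81.0 M⁻¹ min⁻¹)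
    2 substrate → homo dimer (k = 9.30 × 10⁻⁵ M⁻¹ min⁻¹)

Spring has not come to rest at 50 min, which is 0.615 early half-lives: substrate 27.6 % and intermediate 17.7 % still stand. Ten times the time is 6.15 early half-lives, and that count leaves 1.41 % of the substrate. The computed spring holds less than that, 0.0832 %, at 500 min. Target there reaches 51.8 %, and side product B climbs from 8.39 % to 24.0 %.

The neighbour flask, spring with 0.086 M of partner, also runs 50 min, and the early half-life holds no term for partner, so my mark for it is again 34.7 %. Computed, it gives 24.6 %, with 29.9 % standing as intermediate.

The runs stem from a simulated flask on assumed constants; noise was put on by code.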